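**Plan**

1. Locants are those of the target ring: C1 = C(OH)CH2OBz, C2 = CHCl, C3=C4, C5 = CHOH, C6 = CHOBz. Cuts, in order: C2–Cl (trans-chlorohydrin ⇒ C1–C2 epoxide + HCl); epoxide O ⇒ 2-(hydroxymethyl)cyclohexa-2,4-dien-1-ol; C3=C4 ⇒ SO2-bridged seven-membered ring (Ramberg–Bäcklund retron); C1=C2 of that ring ⇒ RCM; C6–C1 ⇒ vinyl-metal + aldehyde; C4–S ⇒ thiol + (R)-glycidol.
2. Enabling feature: C3 and C4 are adjacent ring CH carbons that end as a cis CH=CH with no other substituent. They can therefore first be joined through sulfur (C4–SO2–C3) in a 2,3,4,7-tetrahydrothiepine 1,1-dioxide, one atom larger than the carbocycle, and the SO2 then excised.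
3. Forward: glycidol C3 unit, S-allyl unit and 2-(silyloxymethyl)vinyl unit are joined; RCM closes the seven-membered sulfone; ring contraction gives the six-membered 1,3-diene; then epoxide, then chlorohydrin. The cyclohexene ring exists only from the contraction onward.
4. Stereochemistry: C5 from (R)-glycidol; C6 by Cram-chelate addition (syn to C5–O); C1 and C2–O by hydroxyl-directed epoxidation syn to C6–OH; C2–Cl by SN2 inversion of the epoxide.

Key step: step 10

**Route**

Step 1
Reactants: 1 (R)-glycidol; 2 prop-2-ene-1-thiol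
Product: 3 (2R)-3-(prop-2-en-1-ylsulfanyl)propane-1,2-diol
Conditions: Et3N (0.1 equiv), MeOH, 0 °C → rt
Reagents that add atoms: none
Why: Base-catalysed thiol–epoxide opening (SN2 at the unsubstituted epoxide carbon); the stereocentre is not touched, and Payne equilibration of glycidol is degenerate and leads to the same enantiomer.

Step 2
Reactants: 3 (2R)-3-(prop-2-en-1-ylsulfanyl)propane-1,2-diol
Product: 4 (4R)-2-(4-methoxyphenyl)-4-[(prop-2-en-1-ylsulfanyl)methyl]-1,3-dioxolane (both C-2 epimers)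
Conditions: 4-MeOC6H4CH(OMe)2, PPTS (cat.), CH2Cl2, rt
Reagents that add atoms: 4-methoxybenzaldehyde dimethyl acetal, COc1ccc(C(OC)OC)cc1
Why: Acid-catalysed transacetalisation of the 1,2-diol to the p-methoxybenzylidene acetal; the acetal epimers converge in step 3.

Step 3
Reactants: 4 (4R)-2-(4-methoxyphenyl)-4-[(prop-2-en-1-ylsulfanyl)methyl]-1,3-dioxolane
Product: 5 (2R)-2-[(4-methoxybenzyl)oxy]-3-(prop-2-en-1-ylsulfanyl)propan-1-ol
Conditions: DIBAL-H (3 equiv), CH2Cl2, −78 → 0 °C; aq. Rochelle salt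
Reagents that add atoms: none
Why: Regioselective reductive acetal opening: aluminium binds the less hindered primary oxygen, that C–O bond breaks, and hydride reduces the oxocarbenium ion, leaving PMB on the secondary oxygen.

Step 4
Reactants: 5 (2R)-2-[(4-methoxybenzyl)oxy]-3-(prop-2-en-1-ylsulfanyl)propan-1-ol
Product: 6 (2R)-2-[(4-methoxybenzyl)oxy]-3-(prop-2-en-1-ylsulfanyl)propanal
Conditions: Dess–Martin periodinane, CH2Cl2, 0 °C → rt; used crude
Reagents that add atoms: none
Why: Dess–Martin oxidation works without amine base, so it should neither oxidise the sulfide, epimerise the α-alkoxy centre nor eliminate the β-thiolate.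

Step 5
Reactants: 7 2-bromoprop-2-en-1-ol
Product: 8 [(2-bromoprop-2-en-1-yl)oxy](tert-butyl)dimethylsilane
Conditions: TBSCl, imidazole, CH2Cl2, 0 °C → rt
Reagents that add atoms: tert-butyldimethylsilyl chloride, CC(C)(C)[Si](C)(C)Cl
Why: Standard imidazole-mediated silylation of a primary alcohol.

Step 6
Reactants: 8 [(2-bromoprop-2-en-1-yl)oxy](tert-butyl)dimethylsilane; 6 (2R)-2-[(4-methoxybenzyl)oxy]-3-(prop-2-en-1-ylsulfanyl)propanal
Product: 11 (3S,4R)-2-({[tert-butyl(dimethyl)silyl]oxy}methyl)-4-[(4-methoxybenzyl)oxy]-5-(prop-2-en-1-ylsulfanyl)pent-1-en-3-ol, via vinyllithium 9 (not isolated), via vinylmagnesium bromide 10 (not isolated)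
Conditions: 8, t-BuLi (2.0 equiv), Et2O, −78 °C; MgBr2·OEt2, −78 °C; then 6 premixed with MgBr2·OEt2 in CH2Cl2, −78 °C; aq. NH4Cl
Reagents that add atoms: none
Why: Br/Li exchange, transmetalation to magnesium and Cram-chelate 1,2-addition: Mg bridges C=O and the α-OPMB oxygen, and the vinyl group attacks the face opposite the CH2S substituent, which should give the 3,4-syn (threo) alcohol, i.e. (3S).

Step 7
Reactants: 11 (3S,4R)-2-({[tert-butyl(dimethyl)silyl]oxy}methyl)-4-[(4-methoxybenzyl)oxy]-5-(prop-2-en-1-ylsulfanyl)pent-1-en-3-ol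
Product: 12 (3S,4R)-2-({[tert-butyl(dimethyl)silyl]oxy}methyl)-4-[(4-methoxybenzyl)oxy]-5-(prop-2-en-1-ylsulfonyl)pent-1-en-3-ol
Conditions: (NH4)6Mo7O24·4H2O (10 mol %), 30% H2O2, EtOH, 0 °C → rt
Reagents that add atoms: hydrogen peroxide, OO
Why: Molybdate-catalysed sulfide-to-sulfone oxidation is much faster than epoxidation of the unactivated alkenes and leaves PMB and TBS intact.

Step 8
Reactants: 12 (3S,4R)-2-({[tert-butyl(dimethyl)silyl]oxy}methyl)-4-[(4-methoxybenzyl)oxy]-5-(prop-2-en-1-ylsulfonyl)pent-1-en-3-ol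
Product: 13 (3R,4S)-5-({[tert-butyl(dimethyl)silyl]oxy}methyl)-3-[(4-methoxybenzyl)oxy]-2,3,4,7-tetrahydrothiepin-4-ol 1,1-dioxide
Conditions: Grubbs second-generation catalyst (5 mol %), CH2Cl2 (5 mM), 40 °C
Reagents that add atoms: none
Why: Ring-closing metathesis of an allyl sulfone with a 1,1-disubstituted alkene to a trisubstituted cycloalkene; sulfones are tolerated, the free allylic OH keeps the hindered alkene accessible, and no stereocentre is formed.

Step 9
Reactants: 13 (3R,4S)-5-({[tert-butyl(dimethyl)silyl]oxy}methyl)-3-[(4-methoxybenzyl)oxy]-2,3,4,7-tetrahydrothiepin-4-ol 1,1-dioxide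
Product: 14 (3R,4S)-4-{[tert-butyl(dimethyl)silyl]oxy}-5-({[tert-butyl(dimethyl)silyl]oxy}methyl)-3-[(4-methoxybenzyl)oxy]-2,3,4,7-tetrahydrothiepine 1,1-dioxide
Conditions: TBSOTf, 2,6-lutidine, CH2Cl2, −78 → 0 °C
Reagents that add atoms: tert-butyldimethylsilyl trifluoromethanesulfonate, CC(C)(C)[Si](C)(C)OS(=O)(=O)C(F)(F)F
Why: Silyl triflate silylation of the hindered secondary alcohol, so that no free alkoxide is present during the base-mediated contraction.

Step 10
Reactants: 14 (3R,4S)-4-{[tert-butyl(dimethyl)silyl]oxy}-5-({[tert-butyl(dimethyl)silyl]oxy}methyl)-3-[(4-methoxybenzyl)oxy]-2,3,4,7-tetrahydrothiepine 1,1-dioxide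
Product: 17 tert-butyl{[(1S,6S)-2-({[tert-butyl(dimethyl)silyl]oxy}methyl)-6-[(4-methoxybenzyl)oxy]cyclohexa-2,4-dien-1-yl]oxy}dimethylsilane, via α-bromo sulfone 15 (not isolated), via episulfone 16 (not isolated)
Conditions: CBr2F2, KOH/Al2O3, t-BuOH/CH2Cl2, 0 °C → rt
Reagents that add atoms: none
Why: Ramberg–Bäcklund ring contraction with in-situ halogenation: hydroxide on alumina deprotonates the doubly activated allylic α-CH2 of the sulfone (target C3), the carbanion takes Br+ from CBr2F2 to give 15, the second α-carbanion (target C4) displaces bromide across sulfur to give the cis-fused thiirane 1,1-dioxide 16, and cheletropic loss of SO2 leaves the C3=C4 double bond. The closest known reactions are the Ramberg–Bäcklund conversion of metathesis-derived cyclic allylic sulfones into cyclic 1,3-dienes and of O-protected thiepane polyol dioxides into conduritol-type cyclohexenes. The six-membered carbocycle is closed by the transannular 3-exo-tet C–C bond formation (C4 carbanion onto C3–Br), so the seven-membered ring loses one atom and no other ring remains. No stereocentre is created: the new alkene can only be cis inside the ring, and the C5 and C6 stereocentres carry no acidic hydrogen and are not touched. The step needs 1,3-elimination to beat E1cB loss of the β-PMB-oxide and vinylogous loss of the silyloxy groups; this is secured because bromination occurs first at the more acidic allylic carbon, so the C4 carbanion forms next to an internal electrophile three atoms away, while ether oxides are poor leaving groups.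

Step 11
Reactants: 17 tert-butyl{[(1S,6S)-2-({[tert-butyl(dimethyl)silyl]oxy}methyl)-6-[(4-methoxybenzyl)oxy]cyclohexa-2,4-dien-1-yl]oxy}dimethylsilane
Product: 18 (1S,6S)-2-(hydroxymethyl)-6-[(4-methoxybenzyl)oxy]cyclohexa-2,4-dien-1-ol
Conditions: TBAF, THF, 0 °C; used directly
Reagents that add atoms: none
Why: Fluoride cleaves both silyl ethers and leaves PMB; the basic medium avoids acid-induced aromatisation of the dihydroarene diol.

Step 12
Reactants: 18 (1S,6S)-2-(hydroxymethyl)-6-[(4-methoxybenzyl)oxy]cyclohexa-2,4-dien-1-ol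
Product: 19 (1R,2R,3S,6S)-1-(hydroxymethyl)-3-[(4-methoxybenzyl)oxy]-7-oxabicyclo[4.1.0]hept-4-en-2-ol
Conditions: VO(acac)2 (5 mol %), t-BuOOH, CH2Cl2, 0 °C
Reagents that add atoms: tert-butyl hydroperoxide, CC(C)(C)OO
Why: Vanadium-catalysed hydroxyl-directed epoxidation: the vanadate ester of the allylic hydroxyls delivers oxygen only to the trisubstituted C=C that carries them and from the face of the ring C–OH, which should set C1 and C2–O cis to O6.

Step 13
Reactants: 19 (1R,2R,3S,6S)-1-(hydroxymethyl)-3-[(4-methoxybenzyl)oxy]-7-oxabicyclo[4.1.0]hept-4-en-2-ol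
Product: 20 [(1S,2R,3S,6S)-2-(benzoyloxy)-3-[(4-methoxybenzyl)oxy]-7-oxabicyclo[4.1.0]hept-4-en-1-yl]methyl benzoate
Conditions: BzCl (2.5 equiv), pyridine, DMAP (cat.), CH2Cl2, 0 °C → rt
Reagents that add atoms: benzoyl chloride, O=C(Cl)c1ccccc1
Why: DMAP-catalysed acylation of the primary and the secondary hydroxyl; the only other oxygen is the PMB ether, so no selectivity is needed.

Step 14
Reactants: 20 [(1S,2R,3S,6S)-2-(benzoyloxy)-3-[(4-methoxybenzyl)oxy]-7-oxabicyclo[4.1.0]hept-4-en-1-yl]methyl benzoate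
Product: 21 [(1S,2R,3S,6S)-2-(benzoyloxy)-3-hydroxy-7-oxabicyclo[4.1.0]hept-4-en-1-yl]methyl benzoate
Conditions: DDQ, CH2Cl2/pH 7 buffer (10:1), 0 °C
Reagents that add atoms: none
Why: Oxidative PMB cleavage (benzylic hydride abstraction, hydrolysis of the oxocarbenium ion) under neutral conditions that spare the epoxide and the benzoates.

Step 15
Reactants: 21 [(1S,2R,3S,6S)-2-(benzoyloxy)-3-hydroxy-7-oxabicyclo[4.1.0]hept-4-en-1-yl]methyl benzoate
Product: 22 [(1R,2R,5S,6R)-6-(benzoyloxy)-2-chloro-1,5-dihydroxycyclohex-3-en-1-yl]methyl benzoate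
Conditions: HCl (1 M in Et2O, 1.5 equiv), CH2Cl2, −20 → 0 °C
Reagents that add atoms: hydrogen chloride, Cl
Why: Acid-mediated SN2 opening of the vinyl epoxide by chloride at the allylic carbon with inversion gives the trans-chlorohydrin (C2–Cl anti to C1–OH); the tertiary carbon is deactivated by its two benzoyloxy-bearing neighbours.

**Compound list**

1 | (R)-glycidol | OC[C@@H]1CO1 | starting material
2 | prop-2-ene-1-thiol | C=CCS | starting material
3 | (2R)-3-(prop-2-en-1-ylsulfanyl)propane-1,2-diol | C=CCSC[C@H](O)CO | intermediate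
4 | (4R)-2-(4-methoxyphenyl)-4-[(prop-2-en-1-ylsulfanyl)methyl]-1,3-dioxolane (C-2 epimers) | C=CCSC[C@H]1COC(c2ccc(OC)cc2)O1 | intermediate
5 | (2R)-2-[(4-methoxybenzyl)oxy]-3-(prop-2-en-1-ylsulfanyl)propan-1-ol | C=CCSC[C@H](OCc1ccc(OC)cc1)CO | intermediate
6 | (2R)-2-[(4-methoxybenzyl)oxy]-3-(prop-2-en-1-ylsulfanyl)propanal | C=CCSC[C@H](OCc1ccc(OC)cc1)C=O | intermediate
7 | 2-bromoprop-2-en-1-ol | C=C(Br)CO | starting material
8 | [(2-bromoprop-2-en-1-yl)oxy](tert-butyl)dimethylsilane | C=C(Br)CO[Si](C)(C)C(C)(C)C | intermediate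
9 | [3-{[tert-butyl(dimethyl)silyl]oxy}prop-1-en-2-yl]lithium | [Li]C(=C)CO[Si](C)(C)C(C)(C)C | intermediate (not isolated)
10 | [3-{[tert-butyl(dimethyl)silyl]oxy}prop-1-en-2-yl]magnesium bromide | Br[Mg]C(=C)CO[Si](C)(C)C(C)(C)C | intermediate (not isolated)
11 | (3S,4R)-2-({[tert-butyl(dimethyl)silyl]oxy}methyl)-4-[(4-methoxybenzyl)oxy]-5-(prop-2-en-1-ylsulfanyl)pent-1-en-3-ol | C=CCSC[C@H](OCc1ccc(OC)cc1)[C@@H](O)C(=C)CO[Si](C)(C)C(C)(C)C | intermediate
12 | (3S,4R)-2-({[tert-butyl(dimethyl)silyl]oxy}methyl)-4-[(4-methoxybenzyl)oxy]-5-(prop-2-en-1-ylsulfonyl)pent-1-en-3-ol | C=CCS(=O)(=O)C[C@H](OCc1ccc(OC)cc1)[C@@H](O)C(=C)CO[Si](C)(C)C(C)(C)C | intermediate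
13 | (3R,4S)-5-({[tert-butyl(dimethyl)silyl]oxy}methyl)-3-[(4-methoxybenzyl)oxy]-2,3,4,7-tetrahydrothiepin-4-ol 1,1-dioxide | O=S1(=O)CC=C(CO[Si](C)(C)C(C)(C)C)[C@H](O)[C@@H](OCc2ccc(OC)cc2)C1 | intermediate
14 | (3R,4S)-4-{[tert-butyl(dimethyl)silyl]oxy}-5-({[tert-butyl(dimethyl)silyl]oxy}methyl)-3-[(4-methoxybenzyl)oxy]-2,3,4,7-tetrahydrothiepine 1,1-dioxide | O=S1(=O)CC=C(CO[Si](C)(C)C(C)(C)C)[C@H](O[Si](C)(C)C(C)(C)C)[C@@H](OCc2ccc(OC)cc2)C1 | intermediate
15 | 7-bromo derivative of 14 (C-7 epimers) | O=S1(=O)C(Br)C=C(CO[Si](C)(C)C(C)(C)C)[C@H](O[Si](C)(C)C(C)(C)C)[C@@H](OCc2ccc(OC)cc2)C1 | intermediate (not isolated)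
16 | cis-fused 7-thiabicyclo[4.1.0]hept-2-ene 7,7-dioxide (episulfone) with the substituents of 14 | O=S1(=O)C2C=C(CO[Si](C)(C)C(C)(C)C)[C@H](O[Si](C)(C)C(C)(C)C)[C@@H](OCc3ccc(OC)cc3)C12 | intermediate (not isolated)
17 | tert-butyl{[(1S,6S)-2-({[tert-butyl(dimethyl)silyl]oxy}methyl)-6-[(4-methoxybenzyl)oxy]cyclohexa-2,4-dien-1-yl]oxy}dimethylsilane | CC(C)(C)[Si](C)(C)OCC1=CC=C[C@H](OCc2ccc(OC)cc2)[C@H]1O[Si](C)(C)C(C)(C)C | intermediate
18 | (1S,6S)-2-(hydroxymethyl)-6-[(4-methoxybenzyl)oxy]cyclohexa-2,4-dien-1-ol | OCC1=CC=C[C@H](OCc2ccc(OC)cc2)[C@H]1O | intermediate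
19 | (1R,2R,3S,6S)-1-(hydroxymethyl)-3-[(4-methoxybenzyl)oxy]-7-oxabicyclo[4.1.0]hept-4-en-2-ol | OC[C@]12O[C@H]1C=C[C@H](OCc1ccc(OC)cc1)[C@H]2O | intermediate
20 | [(1S,2R,3S,6S)-2-(benzoyloxy)-3-[(4-methoxybenzyl)oxy]-7-oxabicyclo[4.1.0]hept-4-en-1-yl]methyl benzoate | O=C(OC[C@]12O[C@H]1C=C[C@H](OCc1ccc(OC)cc1)[C@H]2OC(=O)c1ccccc1)c1ccccc1 | intermediate
21 | [(1S,2R,3S,6S)-2-(benzoyloxy)-3-hydroxy-7-oxabicyclo[4.1.0]hept-4-en-1-yl]methyl benzoate | O=C(OC[C@]12O[C@H]1C=C[C@H](O)[C@H]2OC(=O)c1ccccc1)c1ccccc1 | intermediate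
22 | [(1R,2R,5S,6R)-6-(benzoyloxy)-2-chloro-1,5-dihydroxycyclohex-3-en-1-yl]methyl benzoate | O=C(OC[C@]1(O)[C@H](Cl)C=C[C@H](O)[C@H]1OC(=O)c1ccccc1)c1ccccc1 | target

**Step count**

Total steps: 15. Longest linear sequence: 14 (steps 1–4 and 6–15).

**Steps most likely to fail**

Step 10 (ring contraction). The sulfonyl carbanions may lose the β-PMB-oxide (E1cB) or, through the allyl anion, a silyloxy group, faster than they are brominated and cyclised. Hydroxide may also aromatise the diene, or the alkene may migrate into conjugation with the sulfone. The fallback sets out from 14 and returns at 17. It replaces the one-pot halogenative conditions by the classical two-stage Ramberg–Bäcklund with a pre-installed leaving group. LiHMDS (1.05 equiv), THF, −78 °C, then C2Cl6 should give, under kinetic control at the allylic α-carbon, the isolated (3R,4S,7RS)-7-chloro-4-{[tert-butyl(dimethyl)silyl]oxy}-5-({[tert-butyl(dimethyl)silyl]oxy}methyl)-3-[(4-methoxybenzyl)oxy]-2,3,4,7-tetrahydrothiepine 1,1-dioxide F1. KOt-Bu (2 equiv), THF, −78 → −20 °C should then effect 1,3-elimination and SO2 loss to 17. No hydroxide or carbene source is present, and the second carbanion always has its internal electrophile in place.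

Step 6 (vinyl addition). Facial selectivity may be poor because the α-OPMB chelate competes with a β-sulfur chelate and with the open Felkin transition state; enolisation or loss of thiolate from the aldehyde is also possible. The fallback sets out from 11 (as the C-3 epimer mixture) and returns at 11. It moves stereocontrol from the C–C bond formation to a catalyst-controlled carbonyl reduction. Dess–Martin oxidation should give (4R)-2-({[tert-butyl(dimethyl)silyl]oxy}methyl)-4-[(4-methoxybenzyl)oxy]-5-(prop-2-en-1-ylsulfanyl)pent-1-en-3-one F2. Corey–Bakshi–Shibata reduction ((S)-Me-oxazaborolidine, catecholborane, toluene, −78 °C) should then return (3S)-11, provided the alkenyl group acts as the larger substituent in the Corey model.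

Step 12 (directed epoxidation). The primary allylic hydroxyl may deliver oxygen to either face, the C4=C5 alkene may be epoxidised in competition, or the vinyl epoxide may open. The fallback sets out from 17 and returns at 19, replacing steps 11 and 12. It swaps substrate direction for reagent control. HF·pyridine/pyridine, THF, 0 °C should remove only the primary silyl group to give [(5S,6S)-6-{[tert-butyl(dimethyl)silyl]oxy}-5-[(4-methoxybenzyl)oxy]cyclohexa-1,3-dien-1-yl]methanol F3. Sharpless asymmetric epoxidation (Ti(OiPr)4, L-(+)-diethyl tartrate, t-BuOOH, 4 Å MS, CH2Cl2, −20 °C) should deliver oxygen to the required face of the (E)-2,3-disubstituted allylic alcohol to give [(1S,2R,3S,6S)-2-{[tert-butyl(dimethyl)silyl]oxy}-3-[(4-methoxybenzyl)oxy]-7-oxabicyclo[4.1.0]hept-4-en-1-yl]methanol F4. TBAF, THF, 0 °C then gives 19.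

**Further compounds**

F1 | step 10 | (3R,4S,7RS)-7-chloro-4-{[tert-butyl(dimethyl)silyl]oxy}-5-({[tert-butyl(dimethyl)silyl]oxy}methyl)-3-[(4-methoxybenzyl)oxy]-2,3,4,7-tetrahydrothiepine 1,1-dioxide | O=S1(=O)C(Cl)C=C(CO[Si](C)(C)C(C)(C)C)[C@H](O[Si](C)(C)C(C)(C)C)[C@@H](OCc2ccc(OC)cc2)C1
F2 | step 6 | (4R)-2-({[tert-butyl(dimethyl)silyl]oxy}methyl)-4-[(4-methoxybenzyl)oxy]-5-(prop-2-en-1-ylsulfanyl)pent-1-en-3-one | C=CCSC[C@H](OCc1ccc(OC)cc1)C(=O)C(=C)CO[Si](C)(C)C(C)(C)C
F3 | step 12 | [(5S,6S)-6-{[tert-butyl(dimethyl)silyl]oxy}-5-[(4-methoxybenzyl)oxy]cyclohexa-1,3-dien-1-yl]methanol | OCC1=CC=C[C@H](OCc2ccc(OC)cc2)[C@H]1O[Si](C)(C)C(C)(C)C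
F4 | step 12 | [(1S,2R,3S,6S)-2-{[tert-butyl(dimethyl)silyl]oxy}-3-[(4-methoxybenzyl)oxy]-7-oxabicyclo[4.1.0]hept-4-en-1-yl]methanol | OC[C@]12O[C@H]1C=C[C@H](OCc1ccc(OC)cc1)[C@H]2O[Si](C)(C)C(C)(C)C
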